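**Retrosynthetic overview**

1. Locants: C1 lactone C=O, C2 CH2, C3 CH–OO, C4 C(CH3)–O(lactone), C5 ring CH2, C6 C(CH3)(10-phenyldecyl)–OO. The strategy rests on the C6–C5–C4–O array, which belongs to both rings: the 1,2-dioxane (O–O–C3–C4–C5–C6) and the γ-lactone (C1–C2–C3–C4–O).
2. Both rings are opened in one move, at C5–C6 (dioxane) and C4–O (lactone). This leaves a ketone-derived methoxy peroxyketal at C6, an isopropenyl group (C4=C5) and a carboxyl group (C1), all carried by the C3 peroxide. In the forward sense the 1,2-dioxane closes first and the lactone second, in one flask.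
3. The C3–OO bond comes from SN2 inversion of an (S)-allylic mesylate by the α-methoxy hydroperoxide of 12-phenyldodecan-2-one. C1 travels as a silyl ether and is oxidized once the peroxide is in place.
4. The hydroperoxide comes from methanolic ozonolysis of 2-methyl-12-phenyldodec-1-ene, itself from 1,10-dibromodecane, PhMgBr and isopropenylMgBr by two Kumada-type couplings.
5. The (S)-allylic alcohol comes from Sharpless kinetic resolution of the adduct of isopropenylMgBr and 3-(TBSO)propanal. It is the only stereocentre brought in; C4 and C6 follow from it.

Key step: step 11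

Remark: 3-[(tert-butyldimethylsilyl)oxy]propanal is taken as purchased, and the α-methoxy hydroperoxide is used as the racemate, because its ketal carbon becomes planar in the key step (all peroxyketals below are therefore pairs of ketal epimers).

**Route**

Step 1
Reactants: 1 1,10-dibromodecane (3 equiv); 2 phenylmagnesium bromide
Product: 3 (10-bromodecyl)benzene
Conditions: FeCl3 (5 mol %), TMEDA, THF, 0 °C, slow addition of 2; excess 1 recovered by distillation
Reagents that add atoms: none
Why: Iron-catalysed Kumada-type coupling of an aryl Grignard reagent with a primary alkyl bromide; the excess of the symmetrical dibromide keeps double arylation low.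

Step 2
Reactants: 3 (10-bromodecyl)benzene; 4 isopropenylmagnesium bromide
Product: 5 2-methyl-12-phenyldodec-1-ene
Conditions: Li2CuCl4 (3 mol %), THF–NMP, 0 °C to rt
Reagents that add atoms: none
Why: Copper-catalysed Kumada-type sp2–sp3 coupling of an alkenyl Grignard reagent with a primary bromide, which installs the 1,1-disubstituted alkene needed for the ozonolysis.

Step 3
Reactants: 5 2-methyl-12-phenyldodec-1-ene
Product: 6 2-hydroperoxy-2-methoxy-12-phenyldodecane (racemic)
Conditions: O3 (1 equiv), CH2Cl2–MeOH, NaHCO3, −78 °C; N2 purge; concentrated cold and used without storage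
Reagents that add atoms: ozone [O-][O+]=O; methanol CO
Why: Criegee ozonolysis in methanol, in which the primary ozonide of a 1,1-disubstituted alkene splits into formaldehyde and the ketone O-oxide and methanol traps the latter as the α-methoxy hydroperoxide; the isolated alkene reacts with ozone far faster than the phenyl ring.

Step 4
Reactants: 7 3-[(tert-butyldimethylsilyl)oxy]propanal; 4 isopropenylmagnesium bromide
Product: 8 rac-1-[(tert-butyldimethylsilyl)oxy]-4-methylpent-4-en-3-ol
Conditions: THF, −78 to 0 °C; aq NH4Cl
Reagents that add atoms: none
Why: Grignard 1,2-addition to an aldehyde gives the racemic secondary allylic alcohol with the primary oxygen already protected.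

Step 5
Reactants: 8 rac-1-[(tert-butyldimethylsilyl)oxy]-4-methylpent-4-en-3-ol
Product: 9 (3S)-1-[(tert-butyldimethylsilyl)oxy]-4-methylpent-4-en-3-ol
Conditions: Ti(OiPr)4 (0.2 equiv), D-(−)-DIPT (0.24 equiv), t-BuOOH (0.6 equiv), 4 Å MS, CH2Cl2, −20 °C; chromatography
Reagents that add atoms: none
Why: Sharpless kinetic resolution, in which the D-(−)-tartrate catalyst epoxidizes the (R)-alcohol much faster (to the erythro epoxy alcohol), so that past half conversion the unreacted alcohol should be the (S)-enantiomer in high enantiomeric purity; this fixes the centre that step 7 inverts to C3 of the target.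

Step 6
Reactants: 9 (3S)-1-[(tert-butyldimethylsilyl)oxy]-4-methylpent-4-en-3-ol
Product: 10 (3S)-1-[(tert-butyldimethylsilyl)oxy]-4-methylpent-4-en-3-yl methanesulfonate
Conditions: Ms2O, Et3N, CH2Cl2, −20 °C; used crude at once
Reagents that add atoms: methanesulfonic anhydride CS(=O)(=O)OS(C)(=O)=O
Why: O-Sulfonylation leaves the C–O bond and so the configuration untouched; the anhydride is chosen over the chloride so that no chloride ion is present to displace the allylic sulfonate.

Step 7
Reactants: 10 (3S)-1-[(tert-butyldimethylsilyl)oxy]-4-methylpent-4-en-3-yl methanesulfonate; 6 2-hydroperoxy-2-methoxy-12-phenyldodecane (1.5 equiv)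
Product: 11 tert-butyl{[(3R)-3-[(2-methoxy-12-phenyldodecan-2-yl)peroxy]-4-methylpent-4-en-1-yl]oxy}dimethylsilane (both ketal epimers)
Conditions: CsOH·H2O, DMF, 0 °C
Reagents that add atoms: none
Why: SN2 alkylation of the cesium hydroperoxide (an α-effect nucleophile) by a secondary sulfonate with inversion, so that the (S)-mesylate should give the (3R)-peroxide; the allylic position makes a mesylate reactive enough, and the mixed ketal is inert to base.

Step 8
Reactants: 11 tert-butyl{[(3R)-3-[(2-methoxy-12-phenyldodecan-2-yl)peroxy]-4-methylpent-4-en-1-yl]oxy}dimethylsilane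
Product: 12 (3R)-3-[(2-methoxy-12-phenyldodecan-2-yl)peroxy]-4-methylpent-4-en-1-ol
Conditions: TBAF, AcOH (1:1), THF, 0 °C to rt
Reagents that add atoms: none
Why: Fluoride desilylation; the acetic acid buffer keeps the medium from becoming basic enough for Kornblum–DeLaMare cleavage of the secondary peroxide, and the peroxyketal is stable to fluoride.

Step 9
Reactants: 12 (3R)-3-[(2-methoxy-12-phenyldodecan-2-yl)peroxy]-4-methylpent-4-en-1-ol
Product: 13 (3R)-3-[(2-methoxy-12-phenyldodecan-2-yl)peroxy]-4-methylpent-4-enal
Conditions: Dess–Martin periodinane, NaHCO3, CH2Cl2, 0 °C; crude into step 10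
Reagents that add atoms: none
Why: Dess–Martin oxidation under buffered, non-aqueous conditions with no enolizing base, so that the β-peroxy group should not be lost by E1cB elimination and the acid-labile ketal is not exposed to free acid.

Step 10
Reactants: 13 (3R)-3-[(2-methoxy-12-phenyldodecan-2-yl)peroxy]-4-methylpent-4-enal
Product: 14 (3R)-3-[(2-methoxy-12-phenyldodecan-2-yl)peroxy]-4-methylpent-4-enoic acid (both ketal epimers)
Conditions: NaClO2, NaH2PO4, 2-methyl-2-butene (excess), t-BuOH–H2O, 0 °C; used promptly
Reagents that add atoms: sodium chlorite [Na+].[O-]Cl=O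
Why: Pinnick oxidation of the aldehyde; the scavenger takes up the hypochlorous acid that would otherwise attack the isopropenyl group, and a short exposure to the weakly acidic buffer should be tolerated by the peroxyketal.

Step 11
Reactants: 14 (3R)-3-[(2-methoxy-12-phenyldodecan-2-yl)peroxy]-4-methylpent-4-enoic acid
Product: 16 (3R,4aR,7aR)-3,4a-dimethyl-3-(10-phenyldecyl)tetrahydro-3H-furo[3,2-c][1,2]dioxin-6(4H)-one, via trimethylsilyl ester 15 (not isolated)
Conditions: BSA, CH2Cl2, rt, volatiles removed; then TMSOTf (0.2 equiv), CH2Cl2, −78 to −40 °C; Et3N quench; chromatography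
Reagents that add atoms: none
Why: Proposed new method: TMSOTf removes methoxide from either ketal epimer of the silyl ester to give one peroxycarbenium ion (C6=O+–O–C3), the terminal carbon C5 of the isopropenyl group adds to C6, and the tertiary C4 cation is taken by the carbonyl oxygen of the silyl ester, whose Me3Si group leaves with the methoxide as Me3SiOMe and returns the catalyst; the closest known reaction type is the Lewis-acid cyclization of unsaturated monoperoxyketals to 1,2-dioxanes (a Prins cyclization of a peroxycarbenium ion), in which the cation has so far been ended by halide or by proton loss and not by a carboxyl group. The 1,2-dioxane closes 6-endo at both π bonds through a chair, and the γ-lactone then closes by 5-exo capture of the ring cation. Regioselectivity rests on Markovnikov polarization of the 1,1-disubstituted alkene: bonding at C5 puts the charge on tertiary C4, whereas the 1,2-dioxolane alternative would need a primary cation. C4 is controlled by C3, because the two-atom arm on C3 can reach only the cation lobe on its own face, which makes the ring fusion cis and C4 R. C6 is controlled by the chair: with the C3 arm equatorial the larger 10-phenyldecyl group should sit anti to the O–O bond of the peroxycarbenium ion and end equatorial, the methyl axial and cis to the lactone oxygen (6R), but the methyl/alkyl bias is small, so the 6-epimer is the expected by-product and is removed by chromatography. The cyclization needs ionization without O–O heterolysis and cation capture faster than proton loss, for which the low temperature, the triflate counter-ion and the five-membered reach of the carboxyl group are relied on.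

**Compound list**

1 | 1,10-dibromodecane | BrCCCCCCCCCCBr | starting material
2 | phenylmagnesium bromide | Br[Mg]c1ccccc1 | starting material
3 | (10-bromodecyl)benzene | BrCCCCCCCCCCc1ccccc1 | intermediate
4 | isopropenylmagnesium bromide | C=C(C)[Mg]Br | starting material
5 | 2-methyl-12-phenyldodec-1-ene | C=C(C)CCCCCCCCCCc1ccccc1 | intermediate
6 | 2-hydroperoxy-2-methoxy-12-phenyldodecane (racemic) | COC(C)(OO)CCCCCCCCCCc1ccccc1 | intermediate
7 | 3-[(tert-butyldimethylsilyl)oxy]propanal | O=CCCO[Si](C)(C)C(C)(C)C | starting material
8 | rac-1-[(tert-butyldimethylsilyl)oxy]-4-methylpent-4-en-3-ol | C=C(C)C(O)CCO[Si](C)(C)C(C)(C)C | intermediate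
9 | (3S)-1-[(tert-butyldimethylsilyl)oxy]-4-methylpent-4-en-3-ol | O[C@@H](CCO[Si](C)(C)C(C)(C)C)C(C)=C | intermediate
10 | (3S)-1-[(tert-butyldimethylsilyl)oxy]-4-methylpent-4-en-3-yl methanesulfonate | CS(=O)(=O)O[C@@H](CCO[Si](C)(C)C(C)(C)C)C(C)=C | intermediate
11 | tert-butyl{[(3R)-3-[(2-methoxy-12-phenyldodecan-2-yl)peroxy]-4-methylpent-4-en-1-yl]oxy}dimethylsilane (ketal epimers) | COC(C)(CCCCCCCCCCc1ccccc1)OO[C@H](CCO[Si](C)(C)C(C)(C)C)C(C)=C | intermediate
12 | (3R)-3-[(2-methoxy-12-phenyldodecan-2-yl)peroxy]-4-methylpent-4-en-1-ol (ketal epimers) | COC(C)(CCCCCCCCCCc1ccccc1)OO[C@H](CCO)C(C)=C | intermediate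
13 | (3R)-3-[(2-methoxy-12-phenyldodecan-2-yl)peroxy]-4-methylpent-4-enal (ketal epimers) | COC(C)(CCCCCCCCCCc1ccccc1)OO[C@H](CC=O)C(C)=C | intermediate
14 | (3R)-3-[(2-methoxy-12-phenyldodecan-2-yl)peroxy]-4-methylpent-4-enoic acid (ketal epimers) | COC(C)(CCCCCCCCCCc1ccccc1)OO[C@H](CC(=O)O)C(C)=C | intermediate
15 | trimethylsilyl (3R)-3-[(2-methoxy-12-phenyldodecan-2-yl)peroxy]-4-methylpent-4-enoate (ketal epimers, not isolated) | COC(C)(CCCCCCCCCCc1ccccc1)OO[C@H](CC(=O)O[Si](C)(C)C)C(C)=C | intermediate
16 | (3R,4aR,7aR)-3,4a-dimethyl-3-(10-phenyldecyl)tetrahydro-3H-furo[3,2-c][1,2]dioxin-6(4H)-one | C[C@@]1(CCCCCCCCCCc2ccccc2)C[C@@]2(C)OC(=O)C[C@H]2OO1 | target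

**Step count**

Total step count: 11. Longest linear sequence: 8 steps (steps 4–11 from 7, or steps 1–3 and 7–11 from 1).

**Steps most likely to fail**

Step 11 (key step). What may go wrong: the C4 cation may lose a proton or be taken by an external nucleophile before the silyl ester closes; the carboxyl oxygen may capture the peroxycarbenium ion instead of the alkene; the Lewis acid may trigger heterolysis of the allylic O–O bond; facial discrimination at C6 may be low. Fallback, from 14 back to 16: the two ring closures are separated and each is run as a reaction of established type. Esterification of 14 with trimethylsilyldiazomethane (MeOH–toluene) gives methyl (3R)-3-[(2-methoxy-12-phenyldodecan-2-yl)peroxy]-4-methylpent-4-enoate F1. TiCl4 (CH2Cl2, −78 °C) then effects the known halide-terminated cyclization of the unsaturated monoperoxyketal to methyl 2-[(3R,6R)-4-chloro-4,6-dimethyl-6-(10-phenyldecyl)-1,2-dioxan-3-yl]acetate F2; both C4 chloride epimers serve. AgOTf (CH2Cl2, 0 °C) ionizes the tertiary chloride and the ester carbonyl closes the cis-fused lactone with loss of its O-methyl group, a silver-assisted lactonization of a γ-halo ester, to reach 16 after the same separation of the C6 epimer.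

Step 7. What may go wrong: attack of the peroxide anion at the terminal CH2 with allylic transposition (SN2′), E2 loss of the sulfonate to a diene, ionization of the allylic mesylate with erosion of configuration, or base-induced cleavage of the secondary peroxide once formed. Fallback, from 6 back to 13: the C3–OO bond is made by asymmetric conjugate addition instead of substitution. Wittig reaction of methacrolein with (triphenylphosphoranylidene)acetaldehyde (toluene, 80 °C) gives (2E)-4-methylpenta-2,4-dienal F3. Iminium-catalysed enantioselective addition of hydroperoxide 6 to the α,β-bond of F3 (diarylprolinol silyl ether, 10–20 mol %, toluene, 0 °C) is an organocatalytic peroxidation of an enal and should give aldehyde 13 directly; the catalyst enantiomer is the one whose shielding group blocks the iminium face leading to 3S (by the usual model the R catalyst). Steps 4–9 are then not needed.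

Step 5. What may go wrong: the 1,1-disubstituted alkene is epoxidized slowly, and an insufficient rate difference between the enantiomers would leave alcohol of inadequate enantiomeric purity in the one step that sets absolute configuration; half of the material is lost by design. Fallback, from 8 back to 9: resolution is replaced by asymmetric reduction. Dess–Martin oxidation of 8 gives 5-[(tert-butyldimethylsilyl)oxy]-2-methylpent-1-en-3-one F4, and Corey–Bakshi–Shibata reduction with the (R)-methyl oxazaborolidine and catecholborane (toluene, −78 °C), the isopropenyl group acting as the large substituent, should give (S)-alcohol 9.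

**Further compounds**

F1 | step 11 | methyl (3R)-3-[(2-methoxy-12-phenyldodecan-2-yl)peroxy]-4-methylpent-4-enoate | COC(C)(CCCCCCCCCCc1ccccc1)OO[C@H](CC(=O)OC)C(C)=C
F2 | step 11 | methyl 2-[(3R,6R)-4-chloro-4,6-dimethyl-6-(10-phenyldecyl)-1,2-dioxan-3-yl]acetate | C[C@@]1(CCCCCCCCCCc2ccccc2)CC(C)(Cl)[C@@H](CC(=O)OC)OO1
F3 | step 7 | (2E)-4-methylpenta-2,4-dienal | C=C(C)/C=C/C=O
F4 | step 5 | 5-[(tert-butyldimethylsilyl)oxy]-2-methylpent-1-en-3-one | C=C(C)C(=O)CCO[Si](C)(C)C(C)(C)C
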